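The numbers in the tables stem from a simulated flask for substances that don't exist.

The stirred vessel of larch receives its starting material steadily over 80 s, while coupling partner and precatalyst stand in it from the start; ash receives everything at once. The question is whether spreading the charge raises the product.

common to all: precatalyst 0.10 mM
- blue: starting material 0.10 M; coupling partner 0.13 M; run made earlier
- amber: starting material 0.10 M; coupling partner 0.087 M; run made earlier
- teal: starting material 0.10 M; coupling partner 0.20 M; run made earlier
- elm: starting material 0.10 M; coupling partner 0.130 M (in portions, 5, over 80 s); first portion at the start, last at 80 s; time 3.0 min
- larch: starting material 0.10 M (fed, over 80 s); coupling partner 0.130 M; all else is in the flask from the start; the feed brings no volume worth counting; time 3.0 min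
- ash: starting material 0.10 M; coupling partner 0.130 M; everything together at the start; time 3.0 min
- maple: starting material 0.10 M; coupling partner 0.130 M (fed, over 80 s); all else is in the flask from the start; the feed brings no volume worth counting; time 3.0 min

| run | time / min | product / % |
|---|---|---|
| blue | 0.250 | 0 |
| blue | 0.417 | 3 |
| blue | 0.667 | 7 |
| blue | 1.00 | 9 |
| blue | 2.00 | 22 |
| blue | 3.00 | 24 |
| amber | 0.500 | 1 |
| amber | 1.00 | 4 |
| amber | 1.50 | 8 |
| amber | 2.00 | 10 |
| amber | 2.50 | 18 |
| amber | 3.00 | 20 |
| teal | 0.200 | 3 |
| teal | 0.667 | 9 |
| teal | 1.00 | 13 |
| teal | 1.50 | 19 |
| teal | 2.50 | 27 |
| teal | 3.00 | 31 |

(readings scatter by 2 percentage points)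

- the numbers in the tables scatter with a standard deviation of 2 percentage points

- which flask leads in amount of product, in percent of the starting material charged ("all alike" within 1.5 percentage points) (elm / larch / ash / maple / all alike)
- how much product is there at the end, in percent of the starting material charged: elm
- how much product is there at the end, in percent of the starting material charged: larch
- how much product is there at the end, in percent of the starting material charged: ash
- how much product is there at the end, in percent of the starting material charged: maple

Blue, the same recipe as ash, climbs from 9 % to 22 % in the minute before 2.00 min, then reaches only 24 % by 3.00 min, although by these readings about 0.106 M of coupling partner remains. We therefore assume that the missing 76.0 % of starting material left by a second path, one taking two molecules of it at a time. Our quantity is 3.17, as read at blue's last point, the odds against product: starting material not turned into product, divided by that which was (the inverse of a selectivity). On this assumption the odds roughly follow the level of starting material.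

For larch, our lower bound is no gain at all, blue's reading less its scatter, 22.0 %. The top of our bracket is an estimate, not a proven limit: a steady feed with nothing consumed averages half the charge during the feed, so we halve the odds, which gives 38.7 %, and starting from blue's reading plus its scatter gives 41.3 %. We commit to larch near that top, ash near 24 %, and elm and maple below amber's 20 %, since elm and maple start with all their starting material while their coupling partner averages over the feed, with nothing consumed, 0.0650 M, less than amber's 0.087 M.

The forecast gave 24 % for ash, 21 % for larch, 20 % for elm and 19.5 % for maple, saying “Ash should lead, though the margin is modest”, and its larch lies below our lower bound. The flasks give 39.6 % in larch, under the top of our bracket, 22.2 % in ash, 14.3 % in elm and 13.9 % in maple, so larch leads.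

    coupling partner + precatalyst → free catalyst + spent reagent (k = 0.0628 L mol⁻¹ s⁻¹)
    catalyst intermediate B → free catalyst + product (k = 52.1 s⁻¹)
    starting material + catalyst intermediate A → catalyst intermediate B (k = 551 L mol⁻¹ s⁻¹)
    coupling partner + free catalyst ⇌ catalyst intermediate A (K = 14.0 L mol⁻¹, k = 5670 L mol⁻¹ s⁻¹)
    2 starting material → homo dimer (k = 0.293 L mol⁻¹ s⁻¹)

Larch ends with odds of 1.52, and homo dimer holds 57.3 % of its charge. At 3.00 min in larch, with starting material at 3.02 %, the step onto catalyst intermediate A uses it 12 times as fast as homo dimer formation does. For a neighbour flask, larch with 0.17 M of starting material, scaling these odds with the charge gives 2.59, which means 27.9 % product, and that neighbour flask holds 29.1 %.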